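**Strategy.** Drimane numbering is used (ring A: C1–C5, C10; ring B: C5–C10). Everything rests on disconnecting the C5–C10 ring-fusion bond, which joins the quaternary C10 to C5 next to the C4 gem-dimethyl carbon, a crowded linkage best made by an early-transition-state radical addition. In one operation the key step decarboxylates an acyclic acid to a tertiary C10 radical, closes ring A by 6-exo addition to an enone and sets C5 and C10 under control of the C3 silyl ether. Its precursor is an open-chain (E)-enone acid whose α-carbon carries the C10 methyl and the C9 aldehyde as its dimethyl acetal; ring B then follows by aldol condensation.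

Key step: step 8

Remark: the target is read as the (3R,5S,9R,10R) isomer (trans-fused, with the C3 acetate, the C10 methyl and the C11 arm on one face); the intermediates between the ester mono-reduction and the key step are carried as mixtures of epimers at C10, because that centre becomes planar in the key step.

**Route**

Step 1
Reactants: 1 dimethyl 2-methylpropanedioate (dimethyl methylmalonate); 2 prop-2-enal (acrolein)
Product: 3 dimethyl 2-methyl-2-(3-oxopropyl)propanedioate
Conditions: NaOMe (5 mol%), MeOH, −10 to 0 °C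
Reagents that add atoms: none
Why: Base-catalysed Michael addition of the doubly stabilised malonate anion to acrolein is a soft 1,4-process that installs the future C10 (with its methyl and two carboxyl carbons), C1, C2 and the C3 aldehyde in one bond formation, with no stereocentre created.

Step 2
Reactants: 3 dimethyl 2-methyl-2-(3-oxopropyl)propanedioate
Product: 5 dimethyl 2-[(3R)-3-hydroxy-4,4-dimethylhex-5-en-1-yl]-2-methylpropanedioate, via borinate ester 4 (not isolated)
Conditions: (−)-Ipc2BH [from (+)-α-pinene], 3-methylbuta-1,2-diene, THF, −25 °C; then 3, −78 °C; then H2O2, NaH2PO4/Na2HPO4 buffer (pH 7), MeOH, 0 °C to rt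
Reagents that add atoms: 3-methylbuta-1,2-diene, CC(C)=C=C
Why: Brown reverse prenylation, in which the γ,γ-dimethylallylborane formed by hydroboration of the allene adds through a closed chair transition state at its tertiary terminus, the isopinocampheyl groups from (+)-α-pinene directing attack to the Si face of the aldehyde so that C3 is set as R, while the malonate esters are inert to the allylborane.

Step 3
Reactants: 5 dimethyl 2-[(3R)-3-hydroxy-4,4-dimethylhex-5-en-1-yl]-2-methylpropanedioate
Product: 6 dimethyl 2-[(3R)-3-[(tert-butyldimethylsilyl)oxy]-4,4-dimethylhex-5-en-1-yl]-2-methylpropanedioate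
Conditions: TBSOTf, 2,6-lutidine, CH2Cl2, −78 to 0 °C
Reagents that add atoms: tert-butyldimethylsilyl trifluoromethanesulfonate, CC(C)(C)[Si](C)(C)OS(=O)(=O)C(F)(F)F
Why: O-silylation with the silyl triflate is fast enough for the neopentyl-type secondary alcohol, proceeds with retention because only the O–H bond reacts, and removes the hydroxyl before it can lactonise onto a malonate ester.

Step 4
Reactants: 6 dimethyl 2-[(3R)-3-[(tert-butyldimethylsilyl)oxy]-4,4-dimethylhex-5-en-1-yl]-2-methylpropanedioate
Product: 7 methyl (5R)-5-[(tert-butyldimethylsilyl)oxy]-2-formyl-2,6,6-trimethyloct-7-enoate (both epimers at C2, the future C10)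
Conditions: iBu2AlH (1.2 equiv), CH2Cl2, −78 °C; then MeOH, aq. potassium sodium tartrate
Reagents that add atoms: none
Why: Partial reduction of a 2,2-disubstituted malonate, in which one hydride adds to one ester and the chelated aluminium hemiacetal persists at −78 °C so that the aldehyde appears only on quench; the new C10 centre forms unselectively, which is harmless because it is erased in step 8.

Step 5
Reactants: 7 methyl (5R)-5-[(tert-butyldimethylsilyl)oxy]-2-formyl-2,6,6-trimethyloct-7-enoate
Product: 8 methyl (5R)-5-[(tert-butyldimethylsilyl)oxy]-2-(dimethoxymethyl)-2,6,6-trimethyloct-7-enoate (both epimers at C2)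
Conditions: MeOSiMe3, Me3SiOTf (cat.), CH2Cl2, −78 to −30 °C
Reagents that add atoms: methoxytrimethylsilane, CO[Si](C)(C)C
Why: Noyori acetalisation converts the hindered, non-enolisable aldehyde into its dimethyl acetal under aprotic, low-temperature conditions that leave the silyl ether, the ester and the vinyl group untouched.

Step 6
Reactants: 8 methyl (5R)-5-[(tert-butyldimethylsilyl)oxy]-2-(dimethoxymethyl)-2,6,6-trimethyloct-7-enoate
Product: 9 (5R)-5-[(tert-butyldimethylsilyl)oxy]-2-(dimethoxymethyl)-2,6,6-trimethyloct-7-enoic acid (both epimers at C2)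
Conditions: KOH, MeOH/H2O, 70 °C; then 1 M HCl to pH 4, 0 °C
Reagents that add atoms: potassium hydroxide, [K+].[OH-]
Why: Saponification by acyl–oxygen cleavage is slow at the quaternary centre but has no competitor, since the acetal, the hindered silyl ether and the alkene are stable to hot alkali and no enolisable or base-labile group is present.

Step 7
Reactants: 9 (5R)-5-[(tert-butyldimethylsilyl)oxy]-2-(dimethoxymethyl)-2,6,6-trimethyloct-7-enoic acid; 10 pent-1-en-3-one
Product: 11 (5R,7E)-5-[(tert-butyldimethylsilyl)oxy]-2-(dimethoxymethyl)-2,6,6-trimethyl-9-oxoundec-7-enoic acid (both epimers at C2)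
Conditions: second-generation Hoveyda–Grubbs catalyst [RuCl2(H2IMes)(=CH-C6H4-2-OiPr)] (5 mol%), 10 (5 equiv), CH2Cl2, 40 °C
Reagents that add atoms: none
Why: Olefin cross-metathesis between the vinyl group on the quaternary C4, which cannot homodimerise, and an excess of the electron-poor vinyl ketone should give the (E)-enone, the ruthenium carbene tolerating the free acid, the acetal and the silyl ether.

Step 8
Reactants: 11 (5R,7E)-5-[(tert-butyldimethylsilyl)oxy]-2-(dimethoxymethyl)-2,6,6-trimethyl-9-oxoundec-7-enoic acid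
Product: 12 1-[(1R,3R,6R)-3-[(tert-butyldimethylsilyl)oxy]-6-(dimethoxymethyl)-2,2,6-trimethylcyclohexyl]butan-2-one
Conditions: [Ir(dF(CF3)ppy)2(dtbbpy)]PF6 (2 mol%), K2HPO4 (1.2 equiv), DMF (0.01 M, degassed), blue LEDs (450 nm), 0 °C to rt
Reagents that add atoms: none
Why: The carboxylate of 11 is oxidised by the photoexcited trivalent iridium complex, CO2 is lost, and the planar, nucleophilic tertiary C10 radical adds to the enone β-carbon C5, after which the α-keto radical at C6 is reduced by the divalent iridium species and protonated, which returns the catalyst. The closest known reaction type is the photoredox decarboxylative Giese addition of tertiary carboxylic acids to enones, used here intramolecularly. Ring A closes in the 6-exo-trig mode (C10 onto C5, the C5=C6 bond staying outside the ring), the 7-endo attack at the α-carbon C6 being electronically and sterically disfavoured. C5 is set by a chair-like transition state in which the C3 silyloxy group and the enone arm are both equatorial, so that C6 ends cis to the C3 oxygen and the absolute configuration of C3 is relayed. C10 is set in the same chair by the smaller methyl taking the axial site, because an axial dimethoxymethyl group would clash with the axial C4 methyl, which places C9 equatorial and trans to C6; both C10 epimers of 11 converge because the radical is planar. The step needs cyclisation to outrun hydrogen-atom capture and intermolecular addition, which high dilution, the polarity match of radical and acceptor and the Thorpe–Ingold effect of the C4 gem-dimethyl group should secure.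

Step 9
Reactants: 12 1-[(1R,3R,6R)-3-[(tert-butyldimethylsilyl)oxy]-6-(dimethoxymethyl)-2,2,6-trimethylcyclohexyl]butan-2-one
Product: 14 (4aS,7R,8aS)-7-[(tert-butyldimethylsilyl)oxy]-3,4a,8,8-tetramethyl-4a,5,6,7,8,8a-hexahydronaphthalen-2(1H)-one, via keto aldehyde 13 (not isolated)
Conditions: TsOH·H2O (cat.), acetone/H2O, rt; then KOH, MeOH, 50 °C
Reagents that add atoms: none
Why: Mild aqueous acid hydrolyses the dimethyl acetal to the non-enolisable C9 aldehyde, and base then drives an intramolecular aldol condensation in which only the C8 enolate of the ethyl ketone can reach C9 through a six-membered transition state (attack from C6 would give a four-membered ring), dehydration giving the C8=C9 enone of ring B without touching C3, C5 or C10.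

Step 10
Reactants: 14 (4aS,7R,8aS)-7-[(tert-butyldimethylsilyl)oxy]-3,4a,8,8-tetramethyl-4a,5,6,7,8,8a-hexahydronaphthalen-2(1H)-one
Product: 15 (2R,4aS,7R,8aS)-7-[(tert-butyldimethylsilyl)oxy]-3,4a,8,8-tetramethyl-1,2,4a,5,6,7,8,8a-octahydronaphthalen-2-ol (C7 hydroxyl cis to the C10 methyl)
Conditions: NaBH4, CeCl3·7H2O, MeOH, −20 °C
Reagents that add atoms: none
Why: Luche reduction delivers hydride 1,2 to the enone and, as with steroidal 4-en-3-ones, axially from the face opposite the angular C10 methyl, so the C7 hydroxyl should end pseudo-equatorial and cis to that methyl (7R).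

Step 11
Reactants: 15 (2R,4aS,7R,8aS)-7-[(tert-butyldimethylsilyl)oxy]-3,4a,8,8-tetramethyl-1,2,4a,5,6,7,8,8a-octahydronaphthalen-2-ol
Product: 16 tributyl({[(2R,4aS,7R,8aS)-7-[(tert-butyldimethylsilyl)oxy]-3,4a,8,8-tetramethyl-1,2,4a,5,6,7,8,8a-octahydronaphthalen-2-yl]oxy}methyl)stannane
Conditions: KH, Bu3SnCH2I, THF, 0 °C to rt
Reagents that add atoms: tributyl(iodomethyl)stannane, CCCC[Sn](CCCC)(CCCC)CI
Why: Williamson etherification of the potassium alkoxide with the reactive α-stannyl iodide gives the stannylmethyl ether with retention at C7, because only the O–H bond is involved.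

Step 12
Reactants: 16 tributyl({[(2R,4aS,7R,8aS)-7-[(tert-butyldimethylsilyl)oxy]-3,4a,8,8-tetramethyl-1,2,4a,5,6,7,8,8a-octahydronaphthalen-2-yl]oxy}methyl)stannane
Product: 18 {(1R,4aS,6R,8aR)-6-[(tert-butyldimethylsilyl)oxy]-2,5,5,8a-tetramethyl-1,4,4a,5,6,7,8,8a-octahydronaphthalen-1-yl}methanol, via lithiomethyl ether 17 (not isolated)
Conditions: n-BuLi, THF, −78 to −40 °C; then aq. NH4Cl
Reagents that add atoms: none
Why: Wittig–Still rearrangement, in which tin–lithium exchange gives an α-alkoxymethyllithium that undergoes a suprafacial [2,3]-sigmatropic shift, forming the C9–C11 bond on the face that carried the C7 oxygen (cis to the C10 methyl, 9R) and moving the double bond to C7=C8.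

Step 13
Reactants: 18 {(1R,4aS,6R,8aR)-6-[(tert-butyldimethylsilyl)oxy]-2,5,5,8a-tetramethyl-1,4,4a,5,6,7,8,8a-octahydronaphthalen-1-yl}methanol; 19 7-hydroxy-2H-chromen-2-one (umbelliferone)
Product: 20 7-{[(1R,4aS,6R,8aR)-6-[(tert-butyldimethylsilyl)oxy]-2,5,5,8a-tetramethyl-1,4,4a,5,6,7,8,8a-octahydronaphthalen-1-yl]methoxy}-2H-chromen-2-one
Conditions: PPh3, DIAD, THF, 0 to 45 °C
Reagents that add atoms: none
Why: Mitsunobu etherification activates the primary C11 alcohol as its alkoxyphosphonium ion, which the acidic coumarin phenol displaces in an SN2 step at the CH2 carbon, no stereocentre being involved.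

Step 14
Reactants: 20 7-{[(1R,4aS,6R,8aR)-6-[(tert-butyldimethylsilyl)oxy]-2,5,5,8a-tetramethyl-1,4,4a,5,6,7,8,8a-octahydronaphthalen-1-yl]methoxy}-2H-chromen-2-one
Product: 21 7-{[(1R,4aS,6R,8aR)-6-hydroxy-2,5,5,8a-tetramethyl-1,4,4a,5,6,7,8,8a-octahydronaphthalen-1-yl]methoxy}-2H-chromen-2-one
Conditions: HF·pyridine, THF/pyridine, 0 °C to rt
Reagents that add atoms: none
Why: Fluoride-driven desilylation relies on the strength of the Si–F bond and, under pyridine-buffered conditions, should spare the coumarin lactone, the aryl ether and the trisubstituted alkene, with retention at C3.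

Step 15
Reactants: 21 7-{[(1R,4aS,6R,8aR)-6-hydroxy-2,5,5,8a-tetramethyl-1,4,4a,5,6,7,8,8a-octahydronaphthalen-1-yl]methoxy}-2H-chromen-2-one
Product: 22 7-{[(1R,4aS,6R,8aR)-6-(acetyloxy)-2,5,5,8a-tetramethyl-1,4,4a,5,6,7,8,8a-octahydronaphthalen-1-yl]methoxy}-2H-chromen-2-one (CNP0224712.1)
Conditions: Ac2O, pyridine, DMAP (cat.), CH2Cl2, rt
Reagents that add atoms: acetic anhydride, CC(=O)OC(C)=O
Why: DMAP-catalysed acylation of the equatorial C3 hydroxyl takes place at oxygen with retention and completes the target.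

**Compound list**

1 | dimethyl 2-methylpropanedioate (dimethyl methylmalonate) | COC(=O)C(C)C(=O)OC | starting material
2 | prop-2-enal (acrolein) | C=CC=O | starting material
3 | dimethyl 2-methyl-2-(3-oxopropyl)propanedioate | COC(=O)C(C)(CCC=O)C(=O)OC | intermediate
4 | borinate ester of 5 (C3–O–B(Ipc)2, Ipc = isopinocampheyl from (+)-α-pinene) | COC(=O)C(C)(CC[C@@H](OB([C@@H]1C[C@@H]2C[C@H]([C@H]1C)C2(C)C)[C@@H]1C[C@@H]2C[C@H]([C@H]1C)C2(C)C)C(C)(C)C=C)C(=O)OC | intermediate
5 | dimethyl 2-[(3R)-3-hydroxy-4,4-dimethylhex-5-en-1-yl]-2-methylpropanedioate | COC(=O)C(C)(CC[C@@H](O)C(C)(C)C=C)C(=O)OC | intermediate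
6 | dimethyl 2-[(3R)-3-[(tert-butyldimethylsilyl)oxy]-4,4-dimethylhex-5-en-1-yl]-2-methylpropanedioate | COC(=O)C(C)(CC[C@@H](O[Si](C)(C)C(C)(C)C)C(C)(C)C=C)C(=O)OC | intermediate
7 | methyl (5R)-5-[(tert-butyldimethylsilyl)oxy]-2-formyl-2,6,6-trimethyloct-7-enoate, both C2 epimers | COC(=O)C(C)(C=O)CC[C@@H](O[Si](C)(C)C(C)(C)C)C(C)(C)C=C | intermediate
8 | methyl (5R)-5-[(tert-butyldimethylsilyl)oxy]-2-(dimethoxymethyl)-2,6,6-trimethyloct-7-enoate, both C2 epimers | COC(=O)C(C)(C(OC)OC)CC[C@@H](O[Si](C)(C)C(C)(C)C)C(C)(C)C=C | intermediate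
9 | (5R)-5-[(tert-butyldimethylsilyl)oxy]-2-(dimethoxymethyl)-2,6,6-trimethyloct-7-enoic acid, both C2 epimers | OC(=O)C(C)(C(OC)OC)CC[C@@H](O[Si](C)(C)C(C)(C)C)C(C)(C)C=C | intermediate
10 | pent-1-en-3-one | CCC(=O)C=C | starting material
11 | (5R,7E)-5-[(tert-butyldimethylsilyl)oxy]-2-(dimethoxymethyl)-2,6,6-trimethyl-9-oxoundec-7-enoic acid, both C2 epimers | CCC(=O)/C=C/C(C)(C)[C@H](O[Si](C)(C)C(C)(C)C)CCC(C)(C(OC)OC)C(=O)O | intermediate
12 | 1-[(1R,3R,6R)-3-[(tert-butyldimethylsilyl)oxy]-6-(dimethoxymethyl)-2,2,6-trimethylcyclohexyl]butan-2-one | CC(C)(C)[Si](C)(C)O[C@@H]1CC[C@@](C)(C(OC)OC)[C@H](CC(=O)CC)C1(C)C | intermediate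
13 | (1R,2R,4R)-4-[(tert-butyldimethylsilyl)oxy]-1,3,3-trimethyl-2-(2-oxobutyl)cyclohexane-1-carbaldehyde | CC(C)(C)[Si](C)(C)O[C@@H]1CC[C@@](C)(C=O)[C@H](CC(=O)CC)C1(C)C | intermediate
14 | (4aS,7R,8aS)-7-[(tert-butyldimethylsilyl)oxy]-3,4a,8,8-tetramethyl-4a,5,6,7,8,8a-hexahydronaphthalen-2(1H)-one | CC(C)(C)[Si](C)(C)O[C@@H]1CC[C@@]2(C)C=C(C)C(=O)C[C@@H]2C1(C)C | intermediate
15 | (2R,4aS,7R,8aS)-7-[(tert-butyldimethylsilyl)oxy]-3,4a,8,8-tetramethyl-1,2,4a,5,6,7,8,8a-octahydronaphthalen-2-ol | CC(C)(C)[Si](C)(C)O[C@@H]1CC[C@@]2(C)C=C(C)[C@H](O)C[C@@H]2C1(C)C | intermediate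
16 | tributyl({[(2R,4aS,7R,8aS)-7-[(tert-butyldimethylsilyl)oxy]-3,4a,8,8-tetramethyl-1,2,4a,5,6,7,8,8a-octahydronaphthalen-2-yl]oxy}methyl)stannane | CC(C)(C)[Si](C)(C)O[C@@H]1CC[C@@]2(C)C=C(C)[C@H](OC[Sn](CCCC)(CCCC)CCCC)C[C@@H]2C1(C)C | intermediate
17 | lithiomethyl ether of 15 (C7–O–CH2Li) | CC(C)(C)[Si](C)(C)O[C@@H]1CC[C@@]2(C)C=C(C)[C@H](OC[Li])C[C@@H]2C1(C)C | intermediate
18 | {(1R,4aS,6R,8aR)-6-[(tert-butyldimethylsilyl)oxy]-2,5,5,8a-tetramethyl-1,4,4a,5,6,7,8,8a-octahydronaphthalen-1-yl}methanol | CC(C)(C)[Si](C)(C)O[C@@H]1CC[C@@]2(C)[C@H](CO)C(C)=CC[C@@H]2C1(C)C | intermediate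
19 | 7-hydroxy-2H-chromen-2-one (umbelliferone) | O=c1ccc2ccc(O)cc2o1 | starting material
20 | 7-{[(1R,4aS,6R,8aR)-6-[(tert-butyldimethylsilyl)oxy]-2,5,5,8a-tetramethyl-1,4,4a,5,6,7,8,8a-octahydronaphthalen-1-yl]methoxy}-2H-chromen-2-one | CC(C)(C)[Si](C)(C)O[C@@H]1CC[C@@]2(C)[C@H](COc3ccc4ccc(=O)oc4c3)C(C)=CC[C@@H]2C1(C)C | intermediate
21 | 7-{[(1R,4aS,6R,8aR)-6-hydroxy-2,5,5,8a-tetramethyl-1,4,4a,5,6,7,8,8a-octahydronaphthalen-1-yl]methoxy}-2H-chromen-2-one | O[C@@H]1CC[C@@]2(C)[C@H](COc3ccc4ccc(=O)oc4c3)C(C)=CC[C@@H]2C1(C)C | intermediate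
22 | 7-{[(1R,4aS,6R,8aR)-6-(acetyloxy)-2,5,5,8a-tetramethyl-1,4,4a,5,6,7,8,8a-octahydronaphthalen-1-yl]methoxy}-2H-chromen-2-one (CNP0224712.1) | CC(=O)O[C@@H]1CC[C@@]2(C)[C@H](COc3ccc4ccc(=O)oc4c3)C(C)=CC[C@@H]2C1(C)C | target

**Step count and risk**

Total step count: 15. Longest linear sequence: 15 steps (from 1 and 2 to 22).

Steps most likely to fail:

1. Step 8. The crowded carboxylate may be oxidised too slowly, the excited catalyst may be diverted by energy transfer to the enone, the C10 radical may capture a hydrogen atom before ring closure, or the chair with an axial C3 silyloxy group may compete and erode the relay from C3. The fallback sets out from 11 and changes the way the radical is released. Acid 11 would be esterified with N-hydroxyphthalimide (iPrN=C=NiPr, DMAP cat., CH2Cl2) to 1,3-dioxoisoindolin-2-yl (5R,7E)-5-[(tert-butyldimethylsilyl)oxy]-2-(dimethoxymethyl)-2,6,6-trimethyl-9-oxoundec-7-enoate F1. Single-electron reduction of this redox-active ester ([Ru(bpy)3](PF6)2, Hantzsch ester, iPr2NEt, dilute CH2Cl2, blue LEDs, low temperature) would trigger fragmentation to the same C10 radical without any oxidation of a carboxylate, and the 6-exo cyclisation would rejoin the route at 12.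

2. Step 12. The α-alkoxymethyllithium may undergo a [1,2]-shift or be protonated instead of rearranging, because the C7–O bond is pseudo-equatorial and C9 must be attacked beside the axial C10 methyl. The fallback sets out from 15 and uses a neutral, thermal [2,3]-shift. Heating 15 with Me2NCH(OMe)2 in xylene at 140–160 °C (Büchi rearrangement of the derived alkoxy(amino)carbene) would transfer one carbon suprafacially from the C7 oxygen to C9 and give (1R,4aS,6R,8aR)-6-[(tert-butyldimethylsilyl)oxy]-N,N,2,5,5,8a-hexamethyl-1,4,4a,5,6,7,8,8a-octahydronaphthalene-1-carboxamide F2. Reduction of the tertiary amide to the primary alcohol (LiEt3BH, THF, 0 °C to rt) would rejoin the route at 18.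

3. Step 7. Productive metathesis at the vinyl group flanked by the quaternary C4 may be slow, while the catalyst is consumed by homodimerisation of the vinyl ketone. The fallback sets out from 9 and builds the enone by olefination. Oxidative cleavage of the vinyl group (OsO4 cat., NaIO4, 2,6-lutidine, dioxane/H2O, Lemieux–Johnson conditions) would give (5R)-5-[(tert-butyldimethylsilyl)oxy]-2-(dimethoxymethyl)-2,6,6-trimethyl-7-oxoheptanoic acid F3, a non-enolisable aldehyde. Horner–Wadsworth–Emmons olefination with dimethyl (2-oxobutyl)phosphonate (LiCl, iPr2NEt in excess to cover the acid, MeCN, rt) would give the (E)-enone and rejoin the route at 11.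

**Further compounds**

F1 | step 8 | 1,3-dioxoisoindolin-2-yl (5R,7E)-5-[(tert-butyldimethylsilyl)oxy]-2-(dimethoxymethyl)-2,6,6-trimethyl-9-oxoundec-7-enoate | CCC(=O)/C=C/C(C)(C)[C@H](O[Si](C)(C)C(C)(C)C)CCC(C)(C(OC)OC)C(=O)ON1C(=O)c2ccccc2C1=O
F2 | step 12 | (1R,4aS,6R,8aR)-6-[(tert-butyldimethylsilyl)oxy]-N,N,2,5,5,8a-hexamethyl-1,4,4a,5,6,7,8,8a-octahydronaphthalene-1-carboxamide | CC(C)(C)[Si](C)(C)O[C@@H]1CC[C@@]2(C)[C@H](C(=O)N(C)C)C(C)=CC[C@@H]2C1(C)C
F3 | step 7 | (5R)-5-[(tert-butyldimethylsilyl)oxy]-2-(dimethoxymethyl)-2,6,6-trimethyl-7-oxoheptanoic acid | OC(=O)C(C)(C(OC)OC)CC[C@@H](O[Si](C)(C)C(C)(C)C)C(C)(C)C=O
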